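The octamer is cut at its seven diaryl ether oxygens into one 2,4,6-trimethoxyphenol (ring A), three copies of one bromo-dimer aldehyde (rings B/C, D/E, F/G) and one fluoro aldehyde (ring H). Rings are lettered A to H from the phloroglucinol end, and C1 is the ring carbon carrying the ether oxygen toward ring A. The key step exploits the fact that the C4–OH of rings C, E, G and H is para to C1. A C4 formyl group first activates C1–F for SNAr; a fourfold Baeyer–Villiger oxidation with formate methanolysis then turns all four C4–CHO into C4–OH in one operation. Its precursor is the heptadeca-O-methyl octamer tetra-aldehyde 15.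

Key step: step 12

Remark on the structure: the target (C48H34O28, 21 hydroxyls, seven ether bridges) has no stereocentre, so no stereocontrol is needed. Compounds 15 and 17 each carry 17 methyl ethers, which accounts for every hydroxyl not made in the key step.

Remark on protection: the C2 oxygen of rings C, E and G is carried as a methoxymethyl (MOM) ether. It is removed by dilute methanolic acid, so no hydrogenolysis is run in the presence of formyl groups.

Dimer 7 is made once (steps 1 to 4) and used in steps 5, 7 and 9.

Step 1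
Reactants: 1 4-fluoro-2,6-dimethoxybenzaldehyde
Product: 2 3-bromo-4-fluoro-2,6-dimethoxybenzaldehyde
Conditions: NBS, MeCN, rt
Reagents that add atoms: N-bromosuccinimide, O=C1CCC(=O)N1Br
Why: Electrophilic aromatic bromination should occur at C3, since C3 and C5 are equivalent, are the only open positions, are each ortho and para to a methoxy group, and the first bromine deactivates the ring toward a second.

Step 2
Reactants: 2 3-bromo-4-fluoro-2,6-dimethoxybenzaldehyde
Product: 4 4-fluoro-3-hydroxy-2,6-dimethoxybenzaldehyde, via pinacol boronate 3 (not isolated)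
Conditions: Pd(dppf)Cl2 (cat.), B2pin2, KOAc, 1,4-dioxane, 90 °C; then 30% aq. H2O2, NaHCO3, THF, 0 °C to rt
Reagents that add atoms: bis(pinacolato)diboron, CC1(C)OB(OC1(C)C)B1OC(C)(C)C(C)(C)O1 (boron of 3); hydrogen peroxide, OO (oxygen of 4)
Why: Miyaura borylation followed by boronate oxidation (1,2-aryl shift from boron to oxygen) should install the C3 oxygen under near-neutral conditions, so that the formyl group and the fluoride para to it never meet hot hydroxide and the 2,6-disubstituted boronate is oxidised before it can protodeboronate.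

Step 3
Reactants: 4 4-fluoro-3-hydroxy-2,6-dimethoxybenzaldehyde
Product: 5 4-fluoro-2,6-dimethoxy-3-(methoxymethoxy)benzaldehyde
Conditions: MOMCl, K2CO3, acetone, 0 °C to rt
Reagents that add atoms: chloromethyl methyl ether, COCCl
Why: Williamson-type O-alkylation of the phenoxide with the highly reactive alpha-chloro ether should proceed at room temperature, far below the temperature at which a phenoxide displaces the ring fluoride.

Step 4
Reactants: 5 4-fluoro-2,6-dimethoxy-3-(methoxymethoxy)benzaldehyde; 6 4-bromo-2,6-dimethoxyphenol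
Product: 7 4-(4-bromo-2,6-dimethoxyphenoxy)-2,6-dimethoxy-3-(methoxymethoxy)benzaldehyde (bromo-dimer)
Conditions: Cs2CO3, DMF, 100 °C, Ar
Reagents that add atoms: none
Why: Nucleophilic aromatic substitution (addition–elimination) should take place at the fluoride para to the formyl group, which stabilises the Meisenheimer adduct, while the unactivated aryl bromide of 6 is inert to phenoxide.

Step 5
Reactants: 7 bromo-dimer; 8 2,4,6-trimethoxyphenol
Product: 9 trimer MOM ether (rings A to C)
Conditions: CuI (cat.), picolinic acid (cat.), K3PO4, DMSO, 90 °C, Ar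
Reagents that add atoms: none
Why: Ullmann-type copper-catalysed diaryl ether coupling with the picolinic acid ligand, a system suited to ortho,ortho-disubstituted phenols, should join the phenoxide to the bromide of 7, which has two free ortho positions, and the non-enolisable aldehyde and the MOM acetal tolerate K3PO4.

Step 6
Reactants: 9 trimer MOM ether
Product: 10 trimer phenol (rings A to C)
Conditions: HCl (2 M in MeOH)–THF, 40 °C; aq. work-up
Reagents that add atoms: none
Why: Acid-catalysed acetal exchange (MOM ether cleavage) should transfer the methoxymethyl group to methanol, while aryl methyl ethers and diaryl ethers are inert to dilute acid and the aqueous work-up leaves the formyl group as the aldehyde.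

Step 7
Reactants: 10 trimer phenol; 7 bromo-dimer
Product: 11 pentamer MOM ether (rings A to E)
Conditions: CuI (cat.), picolinic acid (cat.), K3PO4, DMSO, 100 °C, Ar
Reagents that add atoms: none
Why: The same Ullmann-type coupling should form the ring C C2–O–ring D C1 bond, the hindered ring C phenoxide being the only nucleophile and the unhindered bromide of 7 the only electrophile.

Step 8
Reactants: 11 pentamer MOM ether
Product: 12 pentamer phenol (rings A to E)
Conditions: HCl (2 M in MeOH)–THF, 40 °C; aq. work-up
Reagents that add atoms: none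
Why: Acid-catalysed MOM ether cleavage by acetal exchange with methanol should free the ring E C2 hydroxyl, as in step 6, without touching methyl ethers, diaryl ethers or the two formyl groups.

Step 9
Reactants: 12 pentamer phenol; 7 bromo-dimer
Product: 13 heptamer MOM ether (rings A to G)
Conditions: CuI (cat.), picolinic acid (cat.), K3PO4, DMSO, 100 °C, Ar
Reagents that add atoms: none
Why: A third Ullmann-type copper-catalysed coupling should form the ring E C2–O–ring F C1 bond on the same electronic and steric pattern as step 7.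

Step 10
Reactants: 13 heptamer MOM ether
Product: 14 heptamer phenol (rings A to G)
Conditions: HCl (2 M in MeOH)–THF, 40 °C; aq. work-up
Reagents that add atoms: none
Why: Acid-catalysed MOM ether cleavage by acetal exchange with methanol should free the ring G C2 hydroxyl under the conditions of steps 6 and 8.

Step 11
Reactants: 14 heptamer phenol; 1 4-fluoro-2,6-dimethoxybenzaldehyde
Product: 15 octamer tetra-aldehyde
Conditions: Cs2CO3, DMF, 100 °C, Ar
Reagents that add atoms: none
Why: Nucleophilic aromatic substitution of the fluoride para to the formyl group of 1 by the ring G phenoxide should attach ring H, the unhindered fluoro aldehyde being used in excess to offset the crowding of the nucleophile.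

Step 12
Reactants: 15 octamer tetra-aldehyde
Product: 17 octamer tetraphenol, via octamer tetraformate 16 (not isolated)
Conditions: mCPBA, Na2HPO4, CH2Cl2, 0 °C to rt; aq. Na2S2O3/NaHCO3 wash; then K2CO3 (cat.), MeOH–THF, Ar, rt
Reagents that add atoms: meta-chloroperoxybenzoic acid, OOC(=O)c1cccc(Cl)c1
Why: Each formyl group should add the peracid to give a Criegee adduct, from which the aryl group rather than hydrogen migrates to oxygen with loss of 3-chlorobenzoate, and the four aryl formates are then transesterified by methanol once the oxidant has been washed out. The closest known reaction type is the Baeyer–Villiger (Dakin-type) conversion of 2,6-dimethoxybenzaldehydes into phenols, here run at four sites of one molecule. No ring is closed and no stereocentre is formed. The step needs aryl over hydride migration and aldehyde oxidation over attack on the arene rings; the two methoxy groups ortho to every formyl carbon, together with the para aryloxy oxygen, raise the migratory aptitude of rings C, E, G and H, and the formyl-free rings A, B, D and F see only a modest excess of peracid at low temperature. Solid Na2HPO4 keeps the formates intact while peracid is present, and the phenols are released only after the thiosulfate wash and under argon, so the oxidisable 4-aryloxy-2,6-dimethoxyphenol units never meet the oxidant.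

Step 13
Reactants: 17 octamer tetraphenol
Product: 18 target octamer (CNP0206369.0)
Conditions: BBr3 (excess), CH2Cl2, −78 °C to rt; then degassed H2O, 0 °C, Ar
Reagents that add atoms: none
Why: Lewis acid-mediated aryl methyl ether cleavage (bromide attack on the methyl group of each boron-complexed ether) should remove all 17 methyl groups, while diaryl ether C–O bonds, which have no sp3 carbon for bromide to attack, stay intact.

Compound list

1 | 4-fluoro-2,6-dimethoxybenzaldehyde | COc1cc(F)cc(OC)c1C=O | starting material
2 | 3-bromo-4-fluoro-2,6-dimethoxybenzaldehyde | COc1cc(F)c(Br)c(OC)c1C=O | intermediate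
3 | 4-fluoro-2,6-dimethoxy-3-(4,4,5,5-tetramethyl-1,3,2-dioxaborolan-2-yl)benzaldehyde | COc1cc(F)c(B2OC(C)(C)C(C)(C)O2)c(OC)c1C=O | intermediate (not isolated)
4 | 4-fluoro-3-hydroxy-2,6-dimethoxybenzaldehyde | COc1cc(F)c(O)c(OC)c1C=O | intermediate
5 | 4-fluoro-2,6-dimethoxy-3-(methoxymethoxy)benzaldehyde | COCOc1c(F)cc(OC)c(C=O)c1OC | intermediate
6 | 4-bromo-2,6-dimethoxyphenol | COc1cc(Br)cc(OC)c1O | starting material
7 | 4-(4-bromo-2,6-dimethoxyphenoxy)-2,6-dimethoxy-3-(methoxymethoxy)benzaldehyde (bromo-dimer) | COCOc1c(Oc2c(OC)cc(Br)cc2OC)cc(OC)c(C=O)c1OC | intermediate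
8 | 2,4,6-trimethoxyphenol | COc1cc(OC)c(O)c(OC)c1 | starting material
9 | 2,6-dimethoxy-3-(methoxymethoxy)-4-[2,6-dimethoxy-4-(2,4,6-trimethoxyphenoxy)phenoxy]benzaldehyde (trimer A–C; CHO at C4 and OMOM at C2 of ring C) | COc1cc(OC)c(Oc2cc(OC)c(Oc3cc(OC)c(C=O)c(OC)c3OCOC)c(OC)c2)c(OC)c1 | intermediate
10 | 3-hydroxy-2,6-dimethoxy-4-[2,6-dimethoxy-4-(2,4,6-trimethoxyphenoxy)phenoxy]benzaldehyde (trimer A–C; OH at C2 of ring C) | COc1cc(OC)c(Oc2cc(OC)c(Oc3cc(OC)c(C=O)c(OC)c3O)c(OC)c2)c(OC)c1 | intermediate
11 | pentamer A–E MOM ether (CHO at C4 of rings C and E; OMOM at C2 of ring E; 11 methyl ethers) | COc1cc(OC)c(Oc2cc(OC)c(Oc3cc(OC)c(C=O)c(OC)c3Oc3cc(OC)c(Oc4cc(OC)c(C=O)c(OC)c4OCOC)c(OC)c3)c(OC)c2)c(OC)c1 | intermediate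
12 | pentamer A–E phenol (CHO at C4 of rings C and E; OH at C2 of ring E; 11 methyl ethers) | COc1cc(OC)c(Oc2cc(OC)c(Oc3cc(OC)c(C=O)c(OC)c3Oc3cc(OC)c(Oc4cc(OC)c(C=O)c(OC)c4O)c(OC)c3)c(OC)c2)c(OC)c1 | intermediate
13 | heptamer A–G MOM ether (CHO at C4 of rings C, E and G; OMOM at C2 of ring G; 15 methyl ethers) | COc1cc(OC)c(Oc2cc(OC)c(Oc3cc(OC)c(C=O)c(OC)c3Oc3cc(OC)c(Oc4cc(OC)c(C=O)c(OC)c4Oc4cc(OC)c(Oc5cc(OC)c(C=O)c(OC)c5OCOC)c(OC)c4)c(OC)c3)c(OC)c2)c(OC)c1 | intermediate
14 | heptamer A–G phenol (CHO at C4 of rings C, E and G; OH at C2 of ring G; 15 methyl ethers) | COc1cc(OC)c(Oc2cc(OC)c(Oc3cc(OC)c(C=O)c(OC)c3Oc3cc(OC)c(Oc4cc(OC)c(C=O)c(OC)c4Oc4cc(OC)c(Oc5cc(OC)c(C=O)c(OC)c5O)c(OC)c4)c(OC)c3)c(OC)c2)c(OC)c1 | intermediate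
15 | octamer tetra-aldehyde (CHO at C4 of rings C, E, G and H; 17 methyl ethers) | COc1cc(OC)c(Oc2cc(OC)c(Oc3cc(OC)c(C=O)c(OC)c3Oc3cc(OC)c(Oc4cc(OC)c(C=O)c(OC)c4Oc4cc(OC)c(Oc5cc(OC)c(C=O)c(OC)c5Oc5cc(OC)c(C=O)c(OC)c5)c(OC)c4)c(OC)c3)c(OC)c2)c(OC)c1 | intermediate
16 | octamer tetraformate (OCHO at C4 of rings C, E, G and H; 17 methyl ethers) | COc1cc(OC)c(Oc2cc(OC)c(Oc3cc(OC)c(OC=O)c(OC)c3Oc3cc(OC)c(Oc4cc(OC)c(OC=O)c(OC)c4Oc4cc(OC)c(Oc5cc(OC)c(OC=O)c(OC)c5Oc5cc(OC)c(OC=O)c(OC)c5)c(OC)c4)c(OC)c3)c(OC)c2)c(OC)c1 | intermediate (not isolated)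
17 | octamer tetraphenol (OH at C4 of rings C, E, G and H; 17 methyl ethers) | COc1cc(OC)c(Oc2cc(OC)c(Oc3cc(OC)c(O)c(OC)c3Oc3cc(OC)c(Oc4cc(OC)c(O)c(OC)c4Oc4cc(OC)c(Oc5cc(OC)c(O)c(OC)c5Oc5cc(OC)c(O)c(OC)c5)c(OC)c4)c(OC)c3)c(OC)c2)c(OC)c1 | intermediate
18 | CNP0206369.0, the fully hydroxylated octamer (21 OH, seven ether bridges, achiral) | Oc1cc(O)c(Oc2cc(O)c(Oc3cc(O)c(O)c(O)c3Oc3cc(O)c(Oc4cc(O)c(O)c(O)c4Oc4cc(O)c(Oc5cc(O)c(O)c(O)c5Oc5cc(O)c(O)c(O)c5)c(O)c4)c(O)c3)c(O)c2)c(O)c1 | target

Total step count: 13. Longest linear sequence: 13 steps (1 to 18 through 2, 4, 5, 7, 9 to 15 and 17).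

Steps most likely to fail

Step 12. Oxygen insertion may stay incomplete at one or more of the four hindered sites, hydride may migrate instead of aryl at some sites, or the peracid may attack the electron-rich formyl-free rings. The fallback inverts the order and changes the oxidant class. It sets out from 15: BBr3 in CH2Cl2 (−78 °C to rt, aqueous quench) should cleave all 17 methyl ethers while the formyl groups survive, giving the heptadecahydroxy tetra-aldehyde F1. Every formyl group of this compound is flanked by two ortho hydroxyls, the classical substrate of the Dakin oxidation. Aqueous H2O2 (one equivalent per formyl group) in degassed NaHCO3 solution–THF at 0 °C under argon, followed by acidification, should replace each formyl group by hydroxyl with loss of formic acid. Nucleophilic hydroperoxide does not attack the arene rings electrophilically. The fallback comes back to the route at 18.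

Step 9 (the same concern applies more mildly to steps 5 and 7). The ortho,ortho-disubstituted phenoxide of the pentamer may couple too slowly with the electron-rich bromide, so that hydrodebromination of 7 and thermal degradation of the aldehydes take over. The fallback replaces the Ullmann coupling by a room-temperature Chan–Evans–Lam coupling. It sets out from 7: Miyaura borylation (Pd(dppf)Cl2, B2pin2, KOAc, dioxane, 90 °C) should give the dimer pinacol boronate F2. Oxidative removal of pinacol (NaIO4, NH4OAc, acetone–water) should give the dimer boronic acid F3. This is coupled with phenol 12 using Cu(OAc)2 (divalent copper), pyridine and 4 Å molecular sieves in CH2Cl2 under air at rt, conditions known to accept 2,6-disubstituted phenols. The fallback comes back to the route at 13.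

Step 13. Some of the 17 methyl ethers may resist cleavage, and the free polyphenol may oxidise in air during isolation, so that no clean product is obtained. The fallback isolates the product in masked form. It sets out from 17: after the BBr3 treatment and a methanol quench with evaporation, the crude residue is acetylated (Ac2O, pyridine, DMAP cat., rt) to the air-stable henicosaacetate F4. This can be purified on silica and separated from incompletely demethylated material, which can be resubjected. Acid methanolysis (HCl in degassed MeOH, rt, Ar) then removes the 21 acetyl groups without exposing the pyrogallol-type rings to base. The fallback comes back to the route at 18.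

Further compounds

F1 | step 12 | heptadecahydroxy octamer tetra-aldehyde (CHO at C4 of rings C, E, G and H; all other oxygens free OH) | Oc1cc(O)c(Oc2cc(O)c(Oc3cc(O)c(C=O)c(O)c3Oc3cc(O)c(Oc4cc(O)c(C=O)c(O)c4Oc4cc(O)c(Oc5cc(O)c(C=O)c(O)c5Oc5cc(O)c(C=O)c(O)c5)c(O)c4)c(O)c3)c(O)c2)c(O)c1
F2 | step 9 | 2,6-dimethoxy-3-(methoxymethoxy)-4-[2,6-dimethoxy-4-(4,4,5,5-tetramethyl-1,3,2-dioxaborolan-2-yl)phenoxy]benzaldehyde (dimer pinacol boronate) | COCOc1c(Oc2c(OC)cc(B3OC(C)(C)C(C)(C)O3)cc2OC)cc(OC)c(C=O)c1OC
F3 | step 9 | [4-(4-formyl-3,5-dimethoxy-2-(methoxymethoxy)phenoxy)-3,5-dimethoxyphenyl]boronic acid (dimer boronic acid) | COCOc1c(Oc2c(OC)cc(B(O)O)cc2OC)cc(OC)c(C=O)c1OC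
F4 | step 13 | henicosaacetate of the target (all 21 hydroxyls as acetates) | CC(=O)Oc1cc(OC(C)=O)c(Oc2cc(OC(C)=O)c(Oc3cc(OC(C)=O)c(OC(C)=O)c(OC(C)=O)c3Oc3cc(OC(C)=O)c(Oc4cc(OC(C)=O)c(OC(C)=O)c(OC(C)=O)c4Oc4cc(OC(C)=O)c(Oc5cc(OC(C)=O)c(OC(C)=O)c(OC(C)=O)c5Oc5cc(OC(C)=O)c(OC(C)=O)c(OC(C)=O)c5)c(OC(C)=O)c4)c(OC(C)=O)c3)c(OC(C)=O)c2)c(OC(C)=O)c1
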